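**Retrosynthetic overview**
- The target comes from its 2',4'-bis-TBS ether. Ring A of that ether is dismantled completely by a retro-[4+2]/aromatisation that cuts C8–C8a and C5–C4a.
- Structural feature used: the C4a=C8a bond shared by rings A and C is the enol-ether C5=C6 bond of a 2-aryl-2,3-dihydropyran-4-one. The remaining ring A atoms C5(O)–C6(H)–C7(O)–C8(lavandulyl) are the C1–C4 chain of a γ-lavandulyl acetoacetate, so its nucleophilic end (future C8) faces the electrophilic, O1-bearing C8a.
- Dienophile half: ring B is bought as the benzaldehyde. A catalytic asymmetric hetero-Diels–Alder reaction with Danishefsky diene builds ring C and sets C2. C5 is then sulfenylated and oxidised to the sulfoxide.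
- Diene half: auxiliary-controlled deconjugative prenylation of a senecioyl imide sets the lavandulyl centre. Reduction, iodination, acetoacetate dianion alkylation and double silylation follow.
- Ring order: B (bought), C (hetero-Diels–Alder), A (benzannulation, last, which also joins the two chiral halves).

Key step: step 12

Assumption: the (S)-BINOL/Ti(OiPr)4 catalyst is taken to direct attack to the Si face of the aryl aldehyde, as in related BINOL–titanium additions to aryl aldehydes. If the configurational check on the dihydropyranone shows the opposite, (R)-BINOL is used and nothing else changes.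

Step 1
Reactants: 1 (S)-4-benzyloxazolidin-2-one; 2 3-methylbut-2-enoyl chloride (senecioyl chloride)
Product: 4 (S)-4-benzyl-3-(3-methylbut-2-enoyl)oxazolidin-2-one, via N-lithio oxazolidinone 3 (not isolated)
Conditions: n-BuLi, THF, −78 °C; then 2, −78 → 0 °C
Reagents that add atoms: none
Why: N-acylation of a lithiated Evans auxiliary with an acid chloride is standard and leaves the conjugated alkene alone at low temperature.

Step 2
Reactants: 4 (S)-4-benzyl-3-(3-methylbut-2-enoyl)oxazolidin-2-one; 5 prenyl bromide (1-bromo-3-methylbut-2-ene)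
Product: 7 (4S)-4-benzyl-3-[(2S)-5-methyl-2-(prop-1-en-2-yl)hex-4-enoyl]oxazolidin-2-one, via sodium dienolate 6 (not isolated)
Conditions: NaN(SiMe3)2, THF, −78 °C; then 5, −78 → −40 °C; cold quench
Reagents that add atoms: none
Why: Evans asymmetric alkylation in its deconjugative form: removal of a γ-proton from the s-cis enoyl imide gives the sodium-chelated (Z)-dienolate 6, which reacts at its α-carbon with the allylic bromide (SN2) on the face away from the benzyl group, so the auxiliary sets the new centre as 2S and the double bond ends up as the isopropenyl group.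

Step 3
Reactants: 7 (4S)-4-benzyl-3-[(2S)-5-methyl-2-(prop-1-en-2-yl)hex-4-enoyl]oxazolidin-2-one
Product: 8 (S)-lavandulol [(2S)-5-methyl-2-(prop-1-en-2-yl)hex-4-en-1-ol]
Conditions: LiBH4, H2O (1 equiv), Et2O, 0 °C
Reagents that add atoms: none
Why: Hydride cleavage of an Evans imide at the exocyclic carbonyl is standard, spares both alkenes and the α-centre and returns the auxiliary, and the sign of rotation of 8, which should be opposite to that of natural (R)-lavandulol, checks step 2.

Step 4
Reactants: 8 (S)-lavandulol
Product: 9 (S)-lavandulyl iodide [(3S)-3-(iodomethyl)-2,6-dimethylhepta-1,5-diene]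
Conditions: PPh3, imidazole, I2, CH2Cl2, 0 °C (premixed); then 8, 0 °C → rt, dark
Reagents that add atoms: iodine, II
Why: Appel-type iodination activates the primary hydroxyl as an oxyphosphonium ion and displaces it with iodide at CH2 (SN2), a carbon next to but not at the stereocentre, and premixing the reagents leaves no free iodine for the alkenes.

Step 5
Reactants: 9 (S)-lavandulyl iodide; 10 methyl acetoacetate
Product: 12 methyl (6S)-9-methyl-3-oxo-6-(prop-1-en-2-yl)dec-8-enoate, via acetoacetate dianion 11 (not isolated)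
Conditions: 10, NaH, THF, 0 °C; n-BuLi, 0 °C; then 9, 0 °C → rt; cold 1 M HCl quench
Reagents that add atoms: none
Why: Weiler dianion alkylation: only the more basic terminal carbanion of 11 attacks the primary iodide, so the new C–C bond forms at the γ-carbon (the future C8) and the neighbouring stereocentre is not involved (its label stays S only because of CIP ranking).

Step 6
Reactants: 12 methyl (6S)-9-methyl-3-oxo-6-(prop-1-en-2-yl)dec-8-enoate
Product: 13 methyl (6S)-9-methyl-6-(prop-1-en-2-yl)-3-(trimethylsilyloxy)deca-2,8-dienoate (C2=C3 geometry immaterial)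
Conditions: Me3SiCl, Et3N, toluene, rt; filtration, concentration
Reagents that add atoms: chlorotrimethylsilane, C[Si](C)(C)Cl
Why: O-silylation of the enol form of a β-keto ester under soft enolisation is the established first stage of the Chan-type bis(silyloxy)diene synthesis and touches nothing else in 12.

Step 7
Reactants: 13 methyl (6S)-9-methyl-6-(prop-1-en-2-yl)-3-(trimethylsilyloxy)deca-2,8-dienoate
Product: 15 (3Z,6R)-1-methoxy-9-methyl-6-(prop-1-en-2-yl)-1,3-bis(trimethylsilyloxy)deca-1,3,8-triene, via lithium dienolate 14 (not isolated)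
Conditions: LiN(iPr)2, THF, −78 °C; Me3SiCl, −78 °C → rt; pentane, filtration under argon, used without chromatography
Reagents that add atoms: chlorotrimethylsilane, C[Si](C)(C)Cl
Why: Kinetic γ-deprotonation of the β-silyloxy enoate and O-silylation of the extended enolate 14 is the established second stage of the same diene synthesis, and allylic strain should place the C5 chain trans to C2 (3Z), the geometry that can reach the s-cis conformation (the centre keeps its shape, the label becoming R through CIP ranking).

Step 8
Reactants: 16 2,4-dihydroxy-5-methoxybenzaldehyde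
Product: 17 2,4-bis(tert-butyldimethylsilyloxy)-5-methoxybenzaldehyde
Conditions: TBSCl, imidazole, DMF, rt
Reagents that add atoms: tert-butyldimethylsilyl chloride, CC(C)(C)[Si](C)(C)Cl
Why: Silylation of phenols with TBSCl and imidazole is routine, excess reagent also covers the hydrogen-bonded ortho phenol, and aryl TBS ethers tolerate every later step up to the final fluoride treatment.

Step 9
Reactants: 17 2,4-bis(tert-butyldimethylsilyloxy)-5-methoxybenzaldehyde; 18 Danishefsky diene [(E)-1-methoxy-3-(trimethylsilyloxy)buta-1,3-diene]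
Product: 20 (2S)-2-[2,4-bis(tert-butyldimethylsilyloxy)-5-methoxyphenyl]-2,3-dihydro-4H-pyran-4-one, via Mukaiyama aldol adduct 19 (not isolated)
Conditions: (S)-BINOL (20 mol%), Ti(OiPr)4 (10 mol%), 4 Å MS, Et2O, −20 °C; then CF3CO2H (cat.), CH2Cl2, 0 °C
Reagents that add atoms: none
Why: Catalytic asymmetric hetero-Diels–Alder reaction in its Mukaiyama aldol–cyclisation form: the chiral BINOL–titanium Lewis acid binds the aldehyde and leaves its Si face open to the diene terminus, which sets C2 as S in 19, and acid then closes ring C by 6-endo addition of the oxygen to the methoxy enone with loss of the methoxy group, without touching that centre.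

Step 10
Reactants: 20 (2S)-2-[2,4-bis(tert-butyldimethylsilyloxy)-5-methoxyphenyl]-2,3-dihydro-4H-pyran-4-one
Product: 22 (2S)-2-[2,4-bis(tert-butyldimethylsilyloxy)-5-methoxyphenyl]-5-(phenylsulfanyl)-2,3-dihydro-4H-pyran-4-one, via chloro sulfide adduct 21 (not isolated)
Conditions: PhSCl (freshly distilled), CH2Cl2, −78 °C; then Et3N, −78 → 0 °C
Reagents that add atoms: benzenesulfenyl chloride, ClSc1ccccc1
Why: Electrophilic sulfenylation of a β-oxy enone by addition–elimination, as known for chromones and glycals: C5 is the nucleophilic β-carbon of the enol ether, chloride is held at C6 in 21, and Et3N removes the acidic C5–H with loss of chloride to restore the enone, with C2 a spectator.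

Step 11
Reactants: 22 (2S)-5-(phenylsulfanyl) dihydropyranone
Product: 23 (2S)-2-[2,4-bis(tert-butyldimethylsilyloxy)-5-methoxyphenyl]-5-(phenylsulfinyl)-2,3-dihydro-4H-pyran-4-one (both sulfur epimers, used together)
Conditions: mCPBA (1.0 equiv), CH2Cl2, −78 → −40 °C
Reagents that add atoms: 3-chloroperbenzoic acid, O=C(OO)c1cccc(Cl)c1
Why: Sulfide-to-sulfoxide oxidation with one equivalent of peracid at low temperature is chemoselective because sulfur is far more nucleophilic than the push–pull alkene or ring B, and the new sulfur stereocentre needs no control since it is expelled in step 12.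

Step 12
Reactants: 15 (3Z,6R)-1-methoxy-9-methyl-6-(prop-1-en-2-yl)-1,3-bis(trimethylsilyloxy)deca-1,3,8-triene; 23 (2S)-5-(phenylsulfinyl) dihydropyranone
Product: 27 (2S)-2-[2,4-bis(tert-butyldimethylsilyloxy)-5-methoxyphenyl]-5,7-dihydroxy-8-[(2R)-5-methyl-2-(prop-1-en-2-yl)hex-4-en-1-yl]chroman-4-one, via cycloadduct 24 (not isolated), via cyclohexadiene ketal 25 (not isolated), via bis-TMS flavanone 26 (not isolated)
Conditions: 15 (2.5 equiv), MeC(OSiMe3)=NSiMe3 (BSA), toluene, 60 → 110 °C, sealed tube; then 10% aq. citric acid, THF–MeOH, 0 °C → rt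
Reagents that add atoms: none
Why: Proposed new method: the ketene-acetal diene 15 should engage the C5=C6 bond of 23 in a strongly asynchronous normal-demand Diels–Alder reaction, C8–C8a (diene C4 to pyranone C6) forming ahead of C5–C4a (diene C1 to pyranone C5), so that the six-membered carbocycle ring A is closed onto the intact ring C by intermolecular [4+2] cycloaddition (in the stepwise limit a Mukaiyama–Michael addition followed by six-membered closure of the α-sulfinyl enolate carbon onto the dioxycarbenium carbon). Suprafacial addition keeps the C4a sulfinyl group and C8a–H on the same face of 24, the geometry that the five-centre syn elimination of PhSOH requires, and the resulting 25 loses its C5 methoxy group together with C8–H and aromatises to 26, while BSA silylates the sulfenic acid and the methanol so that neither protonates the diene, and citric acid finally frees only the two ring A phenols. Nearest precedent is the cycloaddition–aromatisation of Brassard- and Chan-type 1-alkoxy-1,3-bis(silyloxy)dienes with bromo- or sulfinylquinones and of oxygenated dienes with chromones carrying a 3-sulfinyl or 3-acyl group (xanthone synthesis), whereas a 5-sulfinyl-2,3-dihydropyran-4-one has not served as the dienophile. The four sp3 carbons created in 24 (C4a, C5, C8, C8a) and the sulfur stereocentre vanish on aromatisation, so no diastereocontrol is asked of the cycloaddition, and C2 and the lavandulyl centre are spectators at which no bond is made or broken under these neutral, aprotic conditions. The selectivity needed is regiochemical and is secured by matched polarity, since the diene terminus with the largest HOMO coefficient meets C6, which lies β to both the ketone and the sulfinyl group, while the unactivated lavandulyl alkenes cannot compete with the doubly activated dienophile. Because the C8a–O1 bond predates ring A, the lavandulyl group can end up only at C8 and no ring A phenol has to be chosen or masked for ring closure.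

Step 13
Reactants: 27 2',4'-bis-TBS ether of the target
Product: 28 (2S)-2-(2,4-dihydroxy-5-methoxyphenyl)-5,7-dihydroxy-8-[(2R)-5-methyl-2-(prop-1-en-2-yl)hex-4-en-1-yl]chroman-4-one (CNP0323048.1)
Conditions: Et3N·3HF, THF, 0 °C → rt; pH 7 phosphate buffer work-up
Reagents that add atoms: none
Why: Fluoride cleavage of aryl silyl ethers under weakly acidic buffering avoids the base that would open ring C by retro-oxa-Michael reaction and epimerise C2, as well as the strong acid that would cyclise the 7-OH onto the lavandulyl alkenes, so both stereocentres should pass unchanged into 28.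

**Compound list**
1 | (S)-4-benzyloxazolidin-2-one | O=C1N[C@@H](Cc2ccccc2)CO1 | starting material
2 | 3-methylbut-2-enoyl chloride | CC(C)=CC(=O)Cl | starting material
3 | N-lithio (S)-4-benzyloxazolidin-2-one | [Li+].O=C1[N-][C@@H](Cc2ccccc2)CO1 | intermediate
4 | (S)-4-benzyl-3-(3-methylbut-2-enoyl)oxazolidin-2-one | CC(C)=CC(=O)N1[C@@H](Cc2ccccc2)COC1=O | intermediate
5 | prenyl bromide | CC(C)=CCBr | starting material
6 | sodium (Z)-dienolate of 4 | [Na+].C=C(C)/C=C(\[O-])N1[C@@H](Cc2ccccc2)COC1=O | intermediate
7 | (4S)-4-benzyl-3-[(2S)-5-methyl-2-(prop-1-en-2-yl)hex-4-enoyl]oxazolidin-2-one | C=C(C)[C@H](CC=C(C)C)C(=O)N1[C@@H](Cc2ccccc2)COC1=O | intermediate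
8 | (S)-lavandulol | C=C(C)[C@H](CC=C(C)C)CO | intermediate
9 | (S)-lavandulyl iodide | C=C(C)[C@H](CC=C(C)C)CI | intermediate
10 | methyl acetoacetate | COC(=O)CC(C)=O | starting material
11 | sodium lithium dianion of methyl acetoacetate | [Na+].[Li+].[CH2-]C(=O)[CH-]C(=O)OC | intermediate
12 | methyl (6S)-9-methyl-3-oxo-6-(prop-1-en-2-yl)dec-8-enoate | C=C(C)[C@H](CC=C(C)C)CCC(=O)CC(=O)OC | intermediate
13 | methyl (6S)-9-methyl-6-(prop-1-en-2-yl)-3-(trimethylsilyloxy)deca-2,8-dienoate | C=C(C)[C@H](CC=C(C)C)CCC(O[Si](C)(C)C)=CC(=O)OC | intermediate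
14 | lithium dienolate of 13 | [Li+].C=C(C)[C@H](CC=C(C)C)C/C=C(O[Si](C)(C)C)/C=C(OC)[O-] | intermediate
15 | (3Z,6R)-1-methoxy-9-methyl-6-(prop-1-en-2-yl)-1,3-bis(trimethylsilyloxy)deca-1,3,8-triene | C=C(C)[C@H](CC=C(C)C)C/C=C(O[Si](C)(C)C)/C=C(OC)O[Si](C)(C)C | intermediate
16 | 2,4-dihydroxy-5-methoxybenzaldehyde | COc1cc(C=O)c(O)cc1O | starting material
17 | 2,4-bis(tert-butyldimethylsilyloxy)-5-methoxybenzaldehyde | COc1cc(C=O)c(O[Si](C)(C)C(C)(C)C)cc1O[Si](C)(C)C(C)(C)C | intermediate
18 | Danishefsky diene | CO/C=C/C(=C)O[Si](C)(C)C | starting material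
19 | (1E,5S)-5-[2,4-bis(tert-butyldimethylsilyloxy)-5-methoxyphenyl]-1-methoxy-5-(trimethylsilyloxy)pent-1-en-3-one | CO/C=C/C(=O)C[C@H](O[Si](C)(C)C)c1cc(OC)c(O[Si](C)(C)C(C)(C)C)cc1O[Si](C)(C)C(C)(C)C | intermediate
20 | (2S)-2-[2,4-bis(tert-butyldimethylsilyloxy)-5-methoxyphenyl]-2,3-dihydro-4H-pyran-4-one | O=C1C=CO[C@H](c2cc(OC)c(O[Si](C)(C)C(C)(C)C)cc2O[Si](C)(C)C(C)(C)C)C1 | intermediate
21 | (2S)-6-chloro-5-(phenylsulfanyl)tetrahydropyran-4-one adduct (C5 and C6 undefined) | O=C1C(Sc2ccccc2)C(Cl)O[C@H](c2cc(OC)c(O[Si](C)(C)C(C)(C)C)cc2O[Si](C)(C)C(C)(C)C)C1 | intermediate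
22 | (2S)-5-(phenylsulfanyl) dihydropyranone | O=C1C(Sc2ccccc2)=CO[C@H](c2cc(OC)c(O[Si](C)(C)C(C)(C)C)cc2O[Si](C)(C)C(C)(C)C)C1 | intermediate
23 | (2S)-5-(phenylsulfinyl) dihydropyranone (sulfur epimers) | O=C1C(S(=O)c2ccccc2)=CO[C@H](c2cc(OC)c(O[Si](C)(C)C(C)(C)C)cc2O[Si](C)(C)C(C)(C)C)C1 | intermediate
24 | [4+2] cycloadduct (C4a, C5, C8, C8a and S undefined) | C=C(C)[C@H](CC=C(C)C)CC1C(O[Si](C)(C)C)=CC(OC)(O[Si](C)(C)C)C2(S(=O)c3ccccc3)C(=O)C[C@@H](c3cc(OC)c(O[Si](C)(C)C(C)(C)C)cc3O[Si](C)(C)C(C)(C)C)OC12 | intermediate
25 | cyclohexadiene ketal after loss of PhSOH (C5 and C8 undefined) | C=C(C)[C@H](CC=C(C)C)CC1C(O[Si](C)(C)C)=CC(OC)(O[Si](C)(C)C)C2=C1O[C@H](c1cc(OC)c(O[Si](C)(C)C(C)(C)C)cc1O[Si](C)(C)C(C)(C)C)CC2=O | intermediate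
26 | 5,7-bis-TMS 2',4'-bis-TBS ether of the target | C=C(C)[C@H](CC=C(C)C)Cc1c(O[Si](C)(C)C)cc(O[Si](C)(C)C)c2c1O[C@H](c1cc(OC)c(O[Si](C)(C)C(C)(C)C)cc1O[Si](C)(C)C(C)(C)C)CC2=O | intermediate
27 | 2',4'-bis-TBS ether of the target | C=C(C)[C@H](CC=C(C)C)Cc1c(O)cc(O)c2c1O[C@H](c1cc(OC)c(O[Si](C)(C)C(C)(C)C)cc1O[Si](C)(C)C(C)(C)C)CC2=O | intermediate
28 | CNP0323048.1, (2S,2''R) | C=C(C)[C@H](CC=C(C)C)Cc1c(O)cc(O)c2c1O[C@H](c1cc(OC)c(O)cc1O)CC2=O | target

**Total step count:** 13
**Longest linear sequence:** 9 (steps 1–7, 12, 13)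

**Steps most likely to fail**

1. Step 12.
   - What may go wrong:
     - The donor oxygen O1 may leave C6 too weakly electrophilic for the hindered, alkyl-bearing diene terminus, so the diene is lost to silyl migration or protodesilylation before it adds.
     - Addition may stop at the open Michael stage.
     - Silyl transfer to the sulfoxide oxygen may divert the dienophile along a Pummerer-type path.
   - Fallback (known chemistry; sets out from 9 and 16, returns at 28). Ring A is bought instead of built.
     - Iodine–lithium exchange on 9 (t-BuLi, pentane–Et2O, −78 °C) and transmetalation with ZnBr2 give [(2S)-5-methyl-2-(prop-1-en-2-yl)hex-4-en-1-yl]zinc bromide F1.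
     - Catalogue 2'-hydroxy-4',6'-bis(methoxymethoxy)acetophenone is iodinated ortho to its free phenol (N-iodosuccinimide, DMF) to give 1-[2-hydroxy-3-iodo-4,6-bis(methoxymethoxy)phenyl]ethanone F2.
     - Negishi coupling of the two (Pd(OAc)2, SPhos, THF, slow addition of the zinc reagent, conditions that tolerate a free phenol) gives 1-{2-hydroxy-4,6-bis(methoxymethoxy)-3-[(2R)-lavandulyl]phenyl}ethanone F3.
     - Aldehyde 16 is protected (MOMCl, iPr2NEt, CH2Cl2) as 5-methoxy-2,4-bis(methoxymethoxy)benzaldehyde F4.
     - Claisen–Schmidt condensation of the ketone with this aldehyde (KOH, EtOH) gives the (E)-2'-hydroxychalcone F5.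
     - The only free phenol of the chalcone lies next to the lavandulyl group, so oxa-Michael closure (NaOAc, EtOH, reflux) can give only the 8-lavandulyl tetra-MOM flavanone F6, as both C2 epimers.
     - Dilute HCl in MeOH removes the MOM groups and gives 28 together with the (2R)-epimer of the target F7. The two are diastereomers and are separated by preparative HPLC.

2. Step 10.
   - What may go wrong: competing attack of the sulfenyl chloride on the electron-rich ring B, double sulfenylation, or loss of aryl silyl ethers to released HCl.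
   - Fallback (sets out from 20, returns at 22). Electrophilic sulfenylation is replaced by halogenation and cross-coupling.
     - Iodine–pyridine α-iodination (I2, pyridine, CH2Cl2, rt), which proceeds by amine addition rather than by aromatic substitution, gives the (2S)-5-iodo-2,3-dihydro-4H-pyran-4-one F8.
     - C–S coupling under zerovalent palladium catalysis (PhSH, Pd2(dba)3, Xantphos, iPr2NEt, dioxane, 80 °C) then delivers 22 under a base too weak to open ring C.

3. Step 9.
   - What may go wrong: slow turnover and poor facial selectivity, because the aldehyde is electron-rich and carries a bulky ortho silyloxy group.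
   - Fallback (sets out from 17 and 18, returns at 20). Catalyst control is given up for resolution.
     - ZnCl2 (THF, rt), then CF3CO2H (cat.), gives the racemic dihydropyranone F9.
     - This is separated by preparative chromatography on a chiral stationary phase into 20 and the (2R)-dihydropyranone F10, which is set aside.
     - Any (2R) material that still passes becomes a diastereomer after step 12 and is removed there.

**Further compounds**
F1 | step 12 | [(2S)-5-methyl-2-(prop-1-en-2-yl)hex-4-en-1-yl]zinc bromide | C=C(C)[C@H](CC=C(C)C)C[Zn]Br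
F2 | step 12 | 1-[2-hydroxy-3-iodo-4,6-bis(methoxymethoxy)phenyl]ethanone | CC(=O)c1c(O)c(I)c(OCOC)cc1OCOC
F3 | step 12 | 1-{2-hydroxy-4,6-bis(methoxymethoxy)-3-[(2R)-lavandulyl]phenyl}ethanone | C=C(C)[C@H](CC=C(C)C)Cc1c(O)c(C(C)=O)c(OCOC)cc1OCOC
F4 | step 12 | 5-methoxy-2,4-bis(methoxymethoxy)benzaldehyde | COCOc1cc(OCOC)c(OC)cc1C=O
F5 | step 12 | (E)-2'-hydroxychalcone | C=C(C)[C@H](CC=C(C)C)Cc1c(O)c(C(=O)/C=C/c2cc(OC)c(OCOC)cc2OCOC)c(OCOC)cc1OCOC
F6 | step 12 | 8-lavandulyl tetra-MOM flavanone (both C2 epimers) | C=C(C)[C@H](CC=C(C)C)Cc1c(OCOC)cc(OCOC)c2c1OC(c1cc(OC)c(OCOC)cc1OCOC)CC2=O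
F7 | step 12 | (2R)-epimer of the target | C=C(C)[C@H](CC=C(C)C)Cc1c(O)cc(O)c2c1O[C@@H](c1cc(OC)c(O)cc1O)CC2=O
F8 | step 10 | (2S)-2-[2,4-bis(tert-butyldimethylsilyloxy)-5-methoxyphenyl]-5-iodo-2,3-dihydro-4H-pyran-4-one | O=C1C(I)=CO[C@H](c2cc(OC)c(O[Si](C)(C)C(C)(C)C)cc2O[Si](C)(C)C(C)(C)C)C1
F9 | step 9 | racemic 2-[2,4-bis(tert-butyldimethylsilyloxy)-5-methoxyphenyl]-2,3-dihydro-4H-pyran-4-one | O=C1C=COC(c2cc(OC)c(O[Si](C)(C)C(C)(C)C)cc2O[Si](C)(C)C(C)(C)C)C1
F10 | step 9 | (2R)-2-[2,4-bis(tert-butyldimethylsilyloxy)-5-methoxyphenyl]-2,3-dihydro-4H-pyran-4-one | O=C1C=CO[C@@H](c2cc(OC)c(O[Si](C)(C)C(C)(C)C)cc2O[Si](C)(C)C(C)(C)C)C1
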